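1. Retrosynthesis: after removal of the silyl and benzyl groups, ring A (C4a, C5, C6, C7, C8, C8a) is cut at C4a–C8a, C5–C6 and C7–C8 in one operation. Its alternating carbon/oxygen substitution is that of a head-to-tail trimer of three O-substituted alkynes, O1–C2–C3–C4 of ring C is the tether between two of them, and each arm methine Ca is a propargylic carbon. This gives diyne 38 (alkynyl ether C8≡C8a–O1, siloxyalkyne C4a≡C5) and siloxyalkyne 22 (C6≡C7).
2. Both partners come from one arm alkyne 19. Oxidation of its acetylide to the ynolate and O-silylation gives 22; hydroboration–oxidation and chlorite oxidation give acid 25, which is esterified with flavan alcohol 32 (cut at O1–C8a) and converted into the alkynyl ether.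
3. Forward order of rings: the oxolane of the arm first (C3′–C4′ by lactone alkylation, C2′–C3′ by aldol, O1′–C5′ by hemiketal reduction), then rings C and A together in the key step. The two aryl ketones of the arm are introduced one after the other through Weinreb amides. Primed locants: C2′ carries 4-benzyloxyphenyl, C3′ the aroyl group, C4′ bears Ca, C5′ carries 2,4-bis(benzyloxy)phenyl.
4. Stereochemistry: Ca from rhodium/BINAP-catalysed aryl addition to a dihydropyranone; C4′ from trans alkylation of that lactone (ring control); C5′ from hydride addition anti to the C4′ substituent; C2′ and C3′ by base equilibration to the all-trans arrangement; flavan C3 from an Evans glycolate alkylation and C2 from chelation-controlled ketone reduction.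
5. The arm ketones travel as silyl-protected carbinols through the strongly basic steps and are restored after the cycloaddition, which itself creates no stereocentre.

Key step: step 21

Assumption: the carbinol carbon made in step 9 is carried as a mixture of epimers because it returns to a ketone in step 23; compounds 18–25 and 33–40 are therefore drawn without a descriptor at that carbon.

**Route**

Step 1
Reactants: 1 5,6-dihydro-2H-pyran-2-one; 2 4-(benzyloxy)phenylboronic acid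
Product: 3 (S)-4-[4-(benzyloxy)phenyl]oxan-2-one
Conditions: Rh(acac)(C2H4)2 (3 mol %), (S)-BINAP, 1,4-dioxane/H2O 10:1, 100 °C
Reagents that add atoms: none
Why: Hayashi–Miyaura rhodium-catalysed asymmetric 1,4-addition of an arylboronic acid to an unsaturated δ-lactone, in which the (S)-BINAP aryl-rhodium species should add to one face of the enoate in the sense known for cyclic enones and set the future Ca as S.

Step 2
Reactants: 3 (S)-4-[4-(benzyloxy)phenyl]oxan-2-one; 4 2-bromo-N-methoxy-N-methylacetamide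
Product: 5 2-[(3R,4S)-4-[4-(benzyloxy)phenyl]-2-oxooxan-3-yl]-N-methoxy-N-methylacetamide
Conditions: LiN(SiMe3)2, THF, −78 °C; then 4, −78 to −40 °C
Reagents that add atoms: none
Why: Enolate alkylation of a 4-aryl δ-lactone, where the electrophile should enter anti to the neighbouring aryl group and give the 3,4-trans lactone, so the future C4′ is fixed relative to Ca inside a ring instead of in an open chain.

Step 3
Reactants: 5 2-[(3R,4S)-4-[4-(benzyloxy)phenyl]-2-oxooxan-3-yl]-N-methoxy-N-methylacetamide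
Product: 7 (2R)-2-{(1S)-1-[4-(benzyloxy)phenyl]-3-oxopropyl}-N1,N4-dimethoxy-N1,N4-dimethylbutanediamide, via hydroxy amide 6 (not isolated)
Conditions: MeNH(OMe)·HCl, AlMe3, CH2Cl2, 0 °C to rt; aqueous work-up; then Dess–Martin periodinane, CH2Cl2, 0 °C
Reagents that add atoms: N,O-dimethylhydroxylamine hydrochloride, CNOC.Cl
Why: Weinreb aminolysis of the lactone by the aluminium amide frees the primary alcohol, and Dess–Martin oxidation of the crude alcohol before it can relactonise gives the aldehyde without touching either stereocentre.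

Step 4
Reactants: 7 (2R)-2-{(1S)-1-[4-(benzyloxy)phenyl]-3-oxopropyl}-N1,N4-dimethoxy-N1,N4-dimethylbutanediamide
Product: 9 (2R)-2-{(1R)-1-[4-(benzyloxy)phenyl]prop-2-yn-1-yl}-N1,N4-dimethoxy-N1,N4-dimethylbutanediamide, via enol nonaflate 8 (not isolated)
Conditions: C4F9SO2F, phosphazene base P2-Et, DMF, −20 °C to rt
Reagents that add atoms: none
Why: One-pot nonaflation–elimination of an enolisable aldehyde (enol nonaflate, then base-induced loss of nonaflate) turns CH2–CHO into C≡CH without adding carbon, and the base should be too weak to deprotonate the amide α-positions or the propargylic Ca–H.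

Step 5
Reactants: 9 (2R)-2-{(1R)-1-[4-(benzyloxy)phenyl]prop-2-yn-1-yl}-N1,N4-dimethoxy-N1,N4-dimethylbutanediamide; 10 1-bromo-2,4-bis(benzyloxy)benzene
Product: 11 (2R)-4-[2,4-bis(benzyloxy)phenyl]-2-{(1R)-1-[4-(benzyloxy)phenyl]prop-2-yn-1-yl}-N-methoxy-N-methyl-4-oxobutanamide
Conditions: 10 (2.1 equiv), n-BuLi (2.1 equiv), THF, −78 °C; then 9, −78 °C, 1 h; AcOH quench at −78 °C
Reagents that add atoms: none
Why: Aryllithium addition to a Weinreb amide stops at the ketone through the chelated tetrahedral intermediate; the first equivalent is spent on the acetylenic C–H, and the second should choose the unhindered CH2-bound amide over the amide on the doubly branched C2, so only one aryl ketone is formed.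

Step 6
Reactants: 11 (2R)-4-[2,4-bis(benzyloxy)phenyl]-2-{(1R)-1-[4-(benzyloxy)phenyl]prop-2-yn-1-yl}-N-methoxy-N-methyl-4-oxobutanamide; 10 1-bromo-2,4-bis(benzyloxy)benzene
Product: 13 (2R)-1,4-bis[2,4-bis(benzyloxy)phenyl]-2-{(1R)-1-[4-(benzyloxy)phenyl]prop-2-yn-1-yl}butane-1,4-dione, via lithium enolate 12 (not isolated)
Conditions: LiN(SiMe3)2 (1.1 equiv), THF, −78 °C; then aryllithium from 10 and n-BuLi (2.2 equiv), −78 to −40 °C; AcOH quench at −78 °C
Reagents that add atoms: none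
Why: In situ protection of the ketone as its lithium enolate (only its CH2 flank can enolise) lets the aryllithium add to the remaining hindered Weinreb amide without attacking the first carbonyl; the tetrahedral chelate prevents over-addition and shields C2 from enolisation until the cold quench returns the 1,4-diketone.

Step 7
Reactants: 13 (2R)-1,4-bis[2,4-bis(benzyloxy)phenyl]-2-{(1R)-1-[4-(benzyloxy)phenyl]prop-2-yn-1-yl}butane-1,4-dione; 14 4-(benzyloxy)benzaldehyde
Product: 16 oxolane ketone as a mixture of C2′/C3′ epimers (C4′/C5′ cis), via hemiketal 15 (not isolated)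
Conditions: LiN(SiMe3)2 (1.05 equiv), THF, −78 °C; 14; AcOH quench; then Et3SiH, BF3·OEt2, CH2Cl2, −78 °C
Reagents that add atoms: none
Why: Lithium-enolate aldol addition at the less hindered CH2 flank and spontaneous hemiketal formation, then ionic hydrogenation of the cyclic oxocarbenium ion, in which hydride should add anti to the bulky C4′ substituent as in lignan oxolane syntheses and set C5′ cis to C4′.

Step 8
Reactants: 16 oxolane ketone as a mixture of C2′/C3′ epimers
Product: 17 [(2S,3S,4S,5R)-5-[2,4-bis(benzyloxy)phenyl]-2-[4-(benzyloxy)phenyl]-4-{(1R)-1-[4-(benzyloxy)phenyl]prop-2-yn-1-yl}oxolan-3-yl][2,4-bis(benzyloxy)phenyl]methanone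
Conditions: NaOMe (0.2 equiv), MeOH/THF, rt
Reagents that add atoms: none
Why: Base equilibration by enolisation and reversible retro-oxa-Michael/oxa-Michael ring opening and closure should funnel the epimers into the most stable oxolane, with the aroyl group trans to both neighbours (2′,3′-trans, 3′,4′-trans, 2′,5′-cis), while C4′ and C5′ cannot epimerise.

Step 9
Reactants: 17 arm alkyne ketone
Product: 18 arm alkyne carbinol (ketone of 17 reduced to CH(OH), epimer mixture at that carbon)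
Conditions: NaBH4, CeCl3·7H2O, MeOH/THF, −20 °C
Reagents that add atoms: none
Why: Luche-type borohydride reduction of the aryl ketone under weakly basic conditions removes the acidic α-hydrogen and the β-alkoxy ketone motif before the organolithium and borane steps.

Step 10
Reactants: 18 arm alkyne carbinol
Product: 19 arm alkyne triethylsilyl ether
Conditions: Et3SiOTf, 2,6-lutidine, CH2Cl2, −78 °C
Reagents that add atoms: triethylsilyl triflate, CC[Si](CC)(CC)OS(=O)(=O)C(F)(F)F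
Why: Silyl triflate/2,6-lutidine silylation of a hindered secondary alcohol is routine and gives an ether stable to amide and alkyllithium bases.

Step 11
Reactants: 19 arm alkyne triethylsilyl ether
Product: 22 arm siloxyalkyne (iPr3SiO–C≡C–Ca), via lithium acetylide 20 (not isolated), via lithium ynolate 21 (not isolated)
Conditions: n-BuLi, THF, −78 °C; LiOOt-Bu (from t-BuOOH and LiN(SiMe3)2), −78 to 0 °C; then iPr3SiOTf, −78 °C
Reagents that add atoms: tert-butyl hydroperoxide, CC(C)(C)OO; triisopropylsilyl triflate, CC(C)[Si](C(C)C)(C(C)C)OS(=O)(=O)C(F)(F)F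
Why: Julia–Kozmin siloxyalkyne synthesis, in which the lithium acetylide is oxidised by the peroxide oxenoid to the ynolate and the bulky silyl triflate silylates it on oxygen, with Ca not involved.

Step 12
Reactants: 19 arm alkyne triethylsilyl ether
Product: 24 arm aldehyde (C≡CH of 19 replaced by CH2CHO), via alkenylborane 23 (not isolated)
Conditions: dicyclohexylborane (from BH3·SMe2 and cyclohexene), THF, 0 °C to rt; then 30% H2O2, pH 7 phosphate buffer, 0 °C
Reagents that add atoms: hydrogen peroxide, OO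
Why: Anti-Markovnikov hydroboration of a terminal alkyne with a dialkylborane places boron on the terminal carbon, and buffered peroxide oxidation of the (E)-alkenylborane gives the enol and hence the aldehyde, whose carbonyl is two bonds from Ca so that this centre cannot enolise.

Step 13
Reactants: 24 arm aldehyde
Product: 25 arm acid (3-aryl-3-(oxolan-3-yl)propanoic acid)
Conditions: NaClO2, NaH2PO4, 2-methyl-2-butene, t-BuOH/THF/H2O, 0 °C
Reagents that add atoms: sodium chlorite, [Na+].[O-]Cl=O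
Why: Pinnick oxidation converts the aldehyde into the carboxylic acid under mildly acidic buffered conditions that spare the silyl ether, while the alkene scavenger removes hypochlorous acid before it can chlorinate the electron-rich arenes.

Step 14
Reactants: 26 (R)-4-benzyl-3-[(benzyloxy)acetyl]-1,3-oxazolidin-2-one; 27 3-bromo-1-(trimethylsilyl)prop-1-yne
Product: 28 (4R)-4-benzyl-3-[(2S)-2-(benzyloxy)-5-(trimethylsilyl)pent-4-ynoyl]-1,3-oxazolidin-2-one
Conditions: NaN(SiMe3)2, THF, −78 °C; then 27, −78 to −45 °C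
Reagents that add atoms: none
Why: Evans asymmetric alkylation of the chelated Z sodium enolate of a glycolate imide, in which the benzyl group of the (R)-auxiliary shields one face and should set the future flavan C3 as S.

Step 15
Reactants: 28 alkylated glycolate imide
Product: 29 (2S)-2-(benzyloxy)-N-methoxy-N-methyl-5-(trimethylsilyl)pent-4-ynamide
Conditions: MeNH(OMe)·HCl, AlMe3, CH2Cl2, 0 °C
Reagents that add atoms: N,O-dimethylhydroxylamine hydrochloride, CNOC.Cl
Why: Aluminium-amide transamination of an acyl oxazolidinone to the Weinreb amide is standard and releases the auxiliary without epimerising the α-alkoxy centre.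

Step 16
Reactants: 29 Weinreb amide; 30 4-(benzyloxy)phenylmagnesium bromide
Product: 31 (2S)-2-(benzyloxy)-1-[4-(benzyloxy)phenyl]-5-(trimethylsilyl)pent-4-yn-1-one
Conditions: 30 (THF solution), THF, −20 to 0 °C; then H2O
Reagents that add atoms: none
Why: Grignard addition to a Weinreb amide gives the aryl ketone through the stable magnesium chelate without over-addition.

Step 17
Reactants: 31 α-benzyloxy ketone
Product: 32 (1R,2S)-2-(benzyloxy)-1-[4-(benzyloxy)phenyl]-5-(trimethylsilyl)pent-4-yn-1-ol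
Conditions: Zn(BH4)2, Et2O, −78 to −20 °C
Reagents that add atoms: none
Why: Chelation-controlled (Cram chelate) reduction of an α-benzyloxy ketone, where hydride should add from the face opposite the propargyl chain and give the anti alcohol, which is the 2,3-trans relationship of the flavan.

Step 18
Reactants: 25 arm acid; 32 flavan alcohol
Product: 33 ester of 25 with 32
Conditions: EDC·HCl, 4-(dimethylamino)pyridine, CH2Cl2, 0 °C to rt
Reagents that add atoms: none
Why: Steglich carbodiimide esterification activates only the acyl group, so the benzylic carbinol C2 is joined to the arm with retention.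

Step 19
Reactants: 33 ester
Product: 35 alkynyl ether (C2–O1–C8a≡C8–Ca, trimethylsilyl alkyne at the other end), via ketene acetal phosphate 34 (not isolated)
Conditions: LiN(iPr)2, THF, −78 °C; ClP(O)(OEt)2, −78 to 0 °C; then t-BuLi, −78 °C
Reagents that add atoms: none
Why: Known ester-to-alkynyl-ether sequence, in which the ester enolate is trapped on oxygen as the ketene acetal phosphate and strong base then removes the vinylic hydrogen with β-elimination of phosphate, leaving the C2–O1 bond and Ca untouched.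

Step 20
Reactants: 35 alkynyl ether
Product: 38 diyne (alkynyl ether plus siloxyalkyne), via lithium acetylide 36 (not isolated), via lithium ynolate 37 (not isolated)
Conditions: MeLi·LiBr, THF, −78 to 0 °C; LiOOt-Bu (from t-BuOOH and LiN(SiMe3)2), −78 to 0 °C; then iPr3SiOTf, −78 °C
Reagents that add atoms: tert-butyl hydroperoxide, CC(C)(C)OO; triisopropylsilyl triflate, CC(C)[Si](C(C)C)(C(C)C)OS(=O)(=O)C(F)(F)F
Why: MeLi·LiBr cleaves the alkynyl C–Si bond to the lithium acetylide, which is oxidised and O-silylated as in step 11; alkynyl ethers should be inert to organolithiums and peroxide anion at low temperature.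

Step 21
Reactants: 38 diyne; 22 arm siloxyalkyne
Product: 39 cycloadduct (protected target: O5 and O7 as triisopropylsilyl ethers, arm carbinols as triethylsilyl ethers, all other oxygens benzylated)
Conditions: [Rh(cod)2]BF4 (10 mol %), (S)-BINAP (10 mol %), pre-activated with H2, CH2Cl2, 0 °C to rt; 22 added over 6 h
Reagents that add atoms: none
Why: Proposed new method: cationic monovalent rhodium with BINAP should bind both alkynes of 38 and couple them oxidatively to a rhodacyclopentadiene, forming C4a–C8a and closing ring C as a six-membered ring through the O1–C2–C3–C4 tether; siloxyalkyne 22 then inserts and reductive elimination forms C5–C6 and C7–C8, closing ring A as the benzene ring. The closest known reaction types are cationic rhodium bisphosphine (2+2+2) cycloadditions of tethered diynes with monoalkynes and benzannulations of siloxyalkynes; a trimer of three O-substituted alkynes that includes a secondary alkyl alkynyl ether has no precedent. No stereocentre is formed, and Ca, C2 and C3 sit one bond away from the reacting carbons and are not touched. The step needs chemoselectivity for the cross-trimer over the homotrimer of 22, which the tethered diyne and slow addition of 22 should secure, and head-to-tail insertion, which is favoured because it keeps the two bulky arms and the two silyloxy groups apart and matches the polarity of the electron-rich alkynes. The benzylic alkynyl ether of 38 can lose ketene by a retro-ene path or rearrange sigmatropically on warming, so the catalyst must turn over at or below room temperature; in return the crowded arene never has to accept a bulky electrophile.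

Step 22
Reactants: 39 cycloadduct
Product: 40 bis-carbinol (both arm CH(OH) free, aryl silyl ethers intact)
Conditions: HF·pyridine, pyridine, THF, 0 °C
Reagents that add atoms: none
Why: Buffered acidic fluoride cleaves alkyl triethylsilyl ethers much faster than hindered aryl triisopropylsilyl ethers, a standard selectivity between alkyl and aryl silyl ethers.

Step 23
Reactants: 40 bis-carbinol
Product: 41 bis-ketone (both arm aryl ketones restored)
Conditions: Dess–Martin periodinane, CH2Cl2, 0 °C to rt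
Reagents that add atoms: none
Why: Dess–Martin oxidation of the two benzylic carbinols restores the aryl ketones under neutral conditions, so C3′ of each oxolane keeps the configuration set in step 8.

Step 24
Reactants: 41 bis-ketone
Product: 42 5,7-diol (all remaining oxygens benzylated)
Conditions: Bu4NF, AcOH, THF, 0 °C
Reagents that add atoms: none
Why: Fluoride cleaves the aryl silyl ethers, and the acetic acid buffer limits base-induced opening of the β-alkoxy ketones, whose thermodynamic configuration is in any case the desired one.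

Step 25
Reactants: 42 5,7-diol
Product: 43 CNP0225367.3 (target)
Conditions: H2 (1 atm), Pd(OH)2 on carbon, THF/MeOH, rt
Reagents that add atoms: none
Why: Hydrogenolysis removes all fourteen benzyl ethers, while the flavan and 2,5-diaryloxolane C–O bonds should survive mild conditions as in catechin and lignan end games.

**Compound list**

1 | 5,6-dihydro-2H-pyran-2-one | O=C1C=CCCO1 | starting material
2 | 4-(benzyloxy)phenylboronic acid | OB(O)c1ccc(OCc2ccccc2)cc1 | starting material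
3 | (S)-4-[4-(benzyloxy)phenyl]oxan-2-one | O=C1C[C@@H](c2ccc(OCc3ccccc3)cc2)CCO1 | intermediate
4 | 2-bromo-N-methoxy-N-methylacetamide | BrCC(=O)N(C)OC | starting material
5 | 2-[(3R,4S)-4-[4-(benzyloxy)phenyl]-2-oxooxan-3-yl]-N-methoxy-N-methylacetamide (3,4-trans) | O1CC[C@H](c7ccc(OCc9ccccc9)cc7)[C@@H](CC(=O)N(C)OC)C1=O | intermediate
6 | (2R)-2-{(1S)-1-[4-(benzyloxy)phenyl]-3-hydroxypropyl}-N1,N4-dimethoxy-N1,N4-dimethylbutanediamide | OCC[C@H](c7ccc(OCc9ccccc9)cc7)[C@@H](CC(=O)N(C)OC)C(=O)N(C)OC | intermediate (not isolated)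
7 | (2R)-2-{(1S)-1-[4-(benzyloxy)phenyl]-3-oxopropyl}-N1,N4-dimethoxy-N1,N4-dimethylbutanediamide | O=CC[C@H](c7ccc(OCc9ccccc9)cc7)[C@@H](CC(=O)N(C)OC)C(=O)N(C)OC | intermediate
8 | enol nonafluorobutanesulfonate of aldehyde 7 (E/Z mixture) | FC(F)(F)C(F)(F)C(F)(F)C(F)(F)S(=O)(=O)OC=C[C@H](c7ccc(OCc9ccccc9)cc7)[C@@H](CC(=O)N(C)OC)C(=O)N(C)OC | intermediate (not isolated)
9 | (2R)-2-{(1R)-1-[4-(benzyloxy)phenyl]prop-2-yn-1-yl}-N1,N4-dimethoxy-N1,N4-dimethylbutanediamide | C#C[C@H](c7ccc(OCc9ccccc9)cc7)[C@@H](CC(=O)N(C)OC)C(=O)N(C)OC | intermediate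
10 | 1-bromo-2,4-bis(benzyloxy)benzene | Brc1ccc(OCc2ccccc2)cc1OCc1ccccc1 | starting material
11 | (2R)-4-[2,4-bis(benzyloxy)phenyl]-2-{(1R)-1-[4-(benzyloxy)phenyl]prop-2-yn-1-yl}-N-methoxy-N-methyl-4-oxobutanamide (keto Weinreb amide) | C#C[C@H](c7ccc(OCc9ccccc9)cc7)[C@@H](CC(=O)c8ccc(OCc9ccccc9)cc8OCc9ccccc9)C(=O)N(C)OC | intermediate
12 | lithium enolate of keto amide 11 (enolised toward CH2, Z geometry expected) | C#C[C@H](c7ccc(OCc9ccccc9)cc7)[C@@H](C=C(O[Li])c8ccc(OCc9ccccc9)cc8OCc9ccccc9)C(=O)N(C)OC | intermediate (not isolated)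
13 | (2R)-1,4-bis[2,4-bis(benzyloxy)phenyl]-2-{(1R)-1-[4-(benzyloxy)phenyl]prop-2-yn-1-yl}butane-1,4-dione | C#C[C@H](c7ccc(OCc9ccccc9)cc7)[C@@H](CC(=O)c8ccc(OCc9ccccc9)cc8OCc9ccccc9)C(=O)c8ccc(OCc9ccccc9)cc8OCc9ccccc9 | intermediate
14 | 4-(benzyloxy)benzaldehyde | O=Cc1ccc(OCc2ccccc2)cc1 | starting material
15 | cyclic hemiketal of the aldol adduct of 13 and 14 (2-hydroxyoxolane, mixture at C2′, C3′ and the hemiketal carbon) | C#C[C@H](c7ccc(OCc9ccccc9)cc7)[C@H]4C(C(=O)c8ccc(OCc9ccccc9)cc8OCc9ccccc9)C(c7ccc(OCc9ccccc9)cc7)OC4(O)c8ccc(OCc9ccccc9)cc8OCc9ccccc9 | intermediate (not isolated)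
16 | oxolane ketone, C4′/C5′ cis, mixture of C2′/C3′ epimers | C#C[C@H](c7ccc(OCc9ccccc9)cc7)[C@H]4C(C(=O)c8ccc(OCc9ccccc9)cc8OCc9ccccc9)C(c7ccc(OCc9ccccc9)cc7)O[C@H]4c8ccc(OCc9ccccc9)cc8OCc9ccccc9 | intermediate
17 | arm alkyne ketone, [(2S,3S,4S,5R)-5-[2,4-bis(benzyloxy)phenyl]-2-[4-(benzyloxy)phenyl]-4-{(1R)-1-[4-(benzyloxy)phenyl]prop-2-yn-1-yl}oxolan-3-yl][2,4-bis(benzyloxy)phenyl]methanone | C#C[C@H](c7ccc(OCc9ccccc9)cc7)[C@H]4[C@H](C(=O)c8ccc(OCc9ccccc9)cc8OCc9ccccc9)[C@@H](c7ccc(OCc9ccccc9)cc7)O[C@H]4c8ccc(OCc9ccccc9)cc8OCc9ccccc9 | intermediate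
18 | arm alkyne carbinol: 17 with C=O reduced to CH(OH) (epimers at that carbon) | C#C[C@H](c7ccc(OCc9ccccc9)cc7)[C@H]4[C@H](C(O)c8ccc(OCc9ccccc9)cc8OCc9ccccc9)[C@@H](c7ccc(OCc9ccccc9)cc7)O[C@H]4c8ccc(OCc9ccccc9)cc8OCc9ccccc9 | intermediate
19 | arm alkyne triethylsilyl ether of 18 | C#C[C@H](c7ccc(OCc9ccccc9)cc7)[C@H]4[C@H](C(O[Si](CC)(CC)CC)c8ccc(OCc9ccccc9)cc8OCc9ccccc9)[C@@H](c7ccc(OCc9ccccc9)cc7)O[C@H]4c8ccc(OCc9ccccc9)cc8OCc9ccccc9 | intermediate
20 | lithium acetylide of 19 | [Li]C#C[C@H](c7ccc(OCc9ccccc9)cc7)[C@H]4[C@H](C(O[Si](CC)(CC)CC)c8ccc(OCc9ccccc9)cc8OCc9ccccc9)[C@@H](c7ccc(OCc9ccccc9)cc7)O[C@H]4c8ccc(OCc9ccccc9)cc8OCc9ccccc9 | intermediate (not isolated)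
21 | lithium ynolate from 19 (LiO–C≡C–Ca) | [Li+].[O-]C#C[C@H](c7ccc(OCc9ccccc9)cc7)[C@H]4[C@H](C(O[Si](CC)(CC)CC)c8ccc(OCc9ccccc9)cc8OCc9ccccc9)[C@@H](c7ccc(OCc9ccccc9)cc7)O[C@H]4c8ccc(OCc9ccccc9)cc8OCc9ccccc9 | intermediate (not isolated)
22 | arm siloxyalkyne, triisopropylsilyl ynol ether of the arm (carries the C6 arm) | CC(C)[Si](C(C)C)(C(C)C)OC#C[C@H](c7ccc(OCc9ccccc9)cc7)[C@H]4[C@H](C(O[Si](CC)(CC)CC)c8ccc(OCc9ccccc9)cc8OCc9ccccc9)[C@@H](c7ccc(OCc9ccccc9)cc7)O[C@H]4c8ccc(OCc9ccccc9)cc8OCc9ccccc9 | intermediate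
23 | (E)-alkenyl(dicyclohexyl)borane from 19 | C1CCCCC1B(C2CCCCC2)/C=C/[C@H](c7ccc(OCc9ccccc9)cc7)[C@H]4[C@H](C(O[Si](CC)(CC)CC)c8ccc(OCc9ccccc9)cc8OCc9ccccc9)[C@@H](c7ccc(OCc9ccccc9)cc7)O[C@H]4c8ccc(OCc9ccccc9)cc8OCc9ccccc9 | intermediate (not isolated)
24 | arm aldehyde, 3-aryl-3-(oxolan-3-yl)propanal from 19 | O=CC[C@H](c7ccc(OCc9ccccc9)cc7)[C@H]4[C@H](C(O[Si](CC)(CC)CC)c8ccc(OCc9ccccc9)cc8OCc9ccccc9)[C@@H](c7ccc(OCc9ccccc9)cc7)O[C@H]4c8ccc(OCc9ccccc9)cc8OCc9ccccc9 | intermediate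
25 | arm acid, 3-aryl-3-(oxolan-3-yl)propanoic acid | OC(=O)C[C@H](c7ccc(OCc9ccccc9)cc7)[C@H]4[C@H](C(O[Si](CC)(CC)CC)c8ccc(OCc9ccccc9)cc8OCc9ccccc9)[C@@H](c7ccc(OCc9ccccc9)cc7)O[C@H]4c8ccc(OCc9ccccc9)cc8OCc9ccccc9 | intermediate
26 | (R)-4-benzyl-3-[(benzyloxy)acetyl]-1,3-oxazolidin-2-one | O=C(COCc1ccccc1)N1[C@H](Cc2ccccc2)COC1=O | starting material
27 | 3-bromo-1-(trimethylsilyl)prop-1-yne | C[Si](C)(C)C#CCBr | starting material
28 | (4R)-4-benzyl-3-[(2S)-2-(benzyloxy)-5-(trimethylsilyl)pent-4-ynoyl]-1,3-oxazolidin-2-one | C[Si](C)(C)C#CC[C@H](OCc1ccccc1)C(=O)N1[C@H](Cc2ccccc2)COC1=O | intermediate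
29 | (2S)-2-(benzyloxy)-N-methoxy-N-methyl-5-(trimethylsilyl)pent-4-ynamide | C[Si](C)(C)C#CC[C@H](OCc1ccccc1)C(=O)N(C)OC | intermediate
30 | 4-(benzyloxy)phenylmagnesium bromide | Br[Mg]c1ccc(OCc2ccccc2)cc1 | starting material
31 | (2S)-2-(benzyloxy)-1-[4-(benzyloxy)phenyl]-5-(trimethylsilyl)pent-4-yn-1-one | C[Si](C)(C)C#CC[C@H](OCc1ccccc1)C(=O)c1ccc(OCc2ccccc2)cc1 | intermediate
32 | (1R,2S)-2-(benzyloxy)-1-[4-(benzyloxy)phenyl]-5-(trimethylsilyl)pent-4-yn-1-ol | C[Si](C)(C)C#CC[C@H](OCc9ccccc9)[C@@H](c7ccc(OCc9ccccc9)cc7)O | intermediate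
33 | ester of arm acid 25 with alcohol 32 | C[Si](C)(C)C#CC[C@H](OCc9ccccc9)[C@@H](c7ccc(OCc9ccccc9)cc7)OC(=O)C[C@H](c7ccc(OCc9ccccc9)cc7)[C@H]4[C@H](C(O[Si](CC)(CC)CC)c8ccc(OCc9ccccc9)cc8OCc9ccccc9)[C@@H](c7ccc(OCc9ccccc9)cc7)O[C@H]4c8ccc(OCc9ccccc9)cc8OCc9ccccc9 | intermediate
34 | ketene acetal diethyl phosphate of ester 33 | C[Si](C)(C)C#CC[C@H](OCc9ccccc9)[C@@H](c7ccc(OCc9ccccc9)cc7)OC(OP(=O)(OCC)OCC)=C[C@H](c7ccc(OCc9ccccc9)cc7)[C@H]4[C@H](C(O[Si](CC)(CC)CC)c8ccc(OCc9ccccc9)cc8OCc9ccccc9)[C@@H](c7ccc(OCc9ccccc9)cc7)O[C@H]4c8ccc(OCc9ccccc9)cc8OCc9ccccc9 | intermediate (not isolated)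
35 | alkynyl ether: 1-alkynyl ether of 32 carrying the C8 arm, trimethylsilyl alkyne end | C[Si](C)(C)C#CC[C@H](OCc9ccccc9)[C@@H](c7ccc(OCc9ccccc9)cc7)OC#C[C@H](c7ccc(OCc9ccccc9)cc7)[C@H]4[C@H](C(O[Si](CC)(CC)CC)c8ccc(OCc9ccccc9)cc8OCc9ccccc9)[C@@H](c7ccc(OCc9ccccc9)cc7)O[C@H]4c8ccc(OCc9ccccc9)cc8OCc9ccccc9 | intermediate
36 | lithium acetylide from 35 after loss of the trimethylsilyl group | [Li]C#CC[C@H](OCc9ccccc9)[C@@H](c7ccc(OCc9ccccc9)cc7)OC#C[C@H](c7ccc(OCc9ccccc9)cc7)[C@H]4[C@H](C(O[Si](CC)(CC)CC)c8ccc(OCc9ccccc9)cc8OCc9ccccc9)[C@@H](c7ccc(OCc9ccccc9)cc7)O[C@H]4c8ccc(OCc9ccccc9)cc8OCc9ccccc9 | intermediate (not isolated)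
37 | lithium ynolate from 36 | [Li+].[O-]C#CC[C@H](OCc9ccccc9)[C@@H](c7ccc(OCc9ccccc9)cc7)OC#C[C@H](c7ccc(OCc9ccccc9)cc7)[C@H]4[C@H](C(O[Si](CC)(CC)CC)c8ccc(OCc9ccccc9)cc8OCc9ccccc9)[C@@H](c7ccc(OCc9ccccc9)cc7)O[C@H]4c8ccc(OCc9ccccc9)cc8OCc9ccccc9 | intermediate (not isolated)
38 | diyne: siloxyalkyne (C4a≡C5), C4–C3–C2–O1 tether, alkynyl ether (C8a≡C8) with the C8 arm | CC(C)[Si](C(C)C)(C(C)C)OC#CC[C@H](OCc9ccccc9)[C@@H](c7ccc(OCc9ccccc9)cc7)OC#C[C@H](c7ccc(OCc9ccccc9)cc7)[C@H]4[C@H](C(O[Si](CC)(CC)CC)c8ccc(OCc9ccccc9)cc8OCc9ccccc9)[C@@H](c7ccc(OCc9ccccc9)cc7)O[C@H]4c8ccc(OCc9ccccc9)cc8OCc9ccccc9 | intermediate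
39 | cycloadduct: (2R,3S)-flavan with both arms, O5/O7 triisopropylsilyl, arm carbinols triethylsilyl, other oxygens benzyl | c9ccccc9CO[C@H]1Cc2c(O[Si](C(C)C)(C(C)C)C(C)C)c([C@H](c7ccc(OCc9ccccc9)cc7)[C@H]4[C@H](C(O[Si](CC)(CC)CC)c8ccc(OCc9ccccc9)cc8OCc9ccccc9)[C@@H](c7ccc(OCc9ccccc9)cc7)O[C@H]4c8ccc(OCc9ccccc9)cc8OCc9ccccc9)c(O[Si](C(C)C)(C(C)C)C(C)C)c([C@H](c7ccc(OCc9ccccc9)cc7)[C@H]4[C@H](C(O[Si](CC)(CC)CC)c8ccc(OCc9ccccc9)cc8OCc9ccccc9)[C@@H](c7ccc(OCc9ccccc9)cc7)O[C@H]4c8ccc(OCc9ccccc9)cc8OCc9ccccc9)c2O[C@@H]1c7ccc(OCc9ccccc9)cc7 | intermediate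
40 | bis-carbinol: 39 with both triethylsilyl groups removed | c9ccccc9CO[C@H]1Cc2c(O[Si](C(C)C)(C(C)C)C(C)C)c([C@H](c7ccc(OCc9ccccc9)cc7)[C@H]4[C@H](C(O)c8ccc(OCc9ccccc9)cc8OCc9ccccc9)[C@@H](c7ccc(OCc9ccccc9)cc7)O[C@H]4c8ccc(OCc9ccccc9)cc8OCc9ccccc9)c(O[Si](C(C)C)(C(C)C)C(C)C)c([C@H](c7ccc(OCc9ccccc9)cc7)[C@H]4[C@H](C(O)c8ccc(OCc9ccccc9)cc8OCc9ccccc9)[C@@H](c7ccc(OCc9ccccc9)cc7)O[C@H]4c8ccc(OCc9ccccc9)cc8OCc9ccccc9)c2O[C@@H]1c7ccc(OCc9ccccc9)cc7 | intermediate
41 | bis-ketone: protected target with silyl ethers at O5 and O7 | c9ccccc9CO[C@H]1Cc2c(O[Si](C(C)C)(C(C)C)C(C)C)c([C@H](c7ccc(OCc9ccccc9)cc7)[C@H]4[C@H](C(=O)c8ccc(OCc9ccccc9)cc8OCc9ccccc9)[C@@H](c7ccc(OCc9ccccc9)cc7)O[C@H]4c8ccc(OCc9ccccc9)cc8OCc9ccccc9)c(O[Si](C(C)C)(C(C)C)C(C)C)c([C@H](c7ccc(OCc9ccccc9)cc7)[C@H]4[C@H](C(=O)c8ccc(OCc9ccccc9)cc8OCc9ccccc9)[C@@H](c7ccc(OCc9ccccc9)cc7)O[C@H]4c8ccc(OCc9ccccc9)cc8OCc9ccccc9)c2O[C@@H]1c7ccc(OCc9ccccc9)cc7 | intermediate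
42 | 5,7-diol: tetradeca-O-benzyl target | c9ccccc9CO[C@H]1Cc2c(O)c([C@H](c7ccc(OCc9ccccc9)cc7)[C@H]4[C@H](C(=O)c8ccc(OCc9ccccc9)cc8OCc9ccccc9)[C@@H](c7ccc(OCc9ccccc9)cc7)O[C@H]4c8ccc(OCc9ccccc9)cc8OCc9ccccc9)c(O)c([C@H](c7ccc(OCc9ccccc9)cc7)[C@H]4[C@H](C(=O)c8ccc(OCc9ccccc9)cc8OCc9ccccc9)[C@@H](c7ccc(OCc9ccccc9)cc7)O[C@H]4c8ccc(OCc9ccccc9)cc8OCc9ccccc9)c2O[C@@H]1c7ccc(OCc9ccccc9)cc7 | intermediate
43 | CNP0225367.3 | O=C(c1ccc(O)cc1O)[C@H]1[C@H]([C@@H](c2ccc(O)cc2)c2c(O)c3c(c([C@H](c4ccc(O)cc4)[C@H]4[C@H](C(=O)c5ccc(O)cc5O)[C@@H](c5ccc(O)cc5)O[C@H]4c4ccc(O)cc4O)c2O)O[C@H](c2ccc(O)cc2)[C@@H](O)C3)[C@H](c2ccc(O)cc2O)O[C@@H]1c1ccc(O)cc1 | target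

**Step count and risks**

Total step count: 25. Longest linear sequence: 20 steps (steps 1–10, 12, 13 and 18–25).

Steps most likely to fail:

1. Step 21. The alkynyl ether may fragment or rearrange before the catalyst engages it, the siloxyalkyne may homotrimerise or insert with the opposite orientation, and the crowded rhodacycle may fail to take up a second hindered alkyne so that turnover stalls. The fallback uses known ketene and benzannulation chemistry, sets out from alkynyl ether 35 and siloxyalkyne 22, and comes back at cycloadduct 39. Compound 35 is taken through the acetylide and ynolate as in step 20 but quenched with water to give the carboxylic acid F1. Activation of F1 with 1-chloro-N,N,2-trimethylprop-1-en-1-amine and Et3N generates the ketene, which adds across the tethered alkynyl ether in an intramolecular ketene (2+2) cycloaddition and gives the fused 3-alkoxycyclobutenone F2, closing ring C. Heating F2 with 22 in toluene at 80 °C (Danheiser benzannulation: electrocyclic opening to the vinylketene, (2+2) with the siloxyalkyne, ring opening, 6π closure and tautomerisation) should give the C5 phenol F3 with the arms at C6 and C8 by the inherent regiochemistry. Silylation of F3 with iPr3SiOTf and 2,6-lutidine gives 39.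

2. Step 19. t-BuLi may remove the allylic, benzylic Ca–H of the ketene acetal phosphate or metalate benzyl ethers instead of the vinylic C–H, which would epimerise Ca, isomerise the product to an allenyl ether or start Wittig-type rearrangements. The fallback builds the alkynyl ether from an α-alkoxy ketone instead of an ester and needs only amide and alkoxide bases; it sets out from arm alkyne 19 and alcohol 32 and comes back at 35. Hydration of 19 (Ph3PAuNTf2, aqueous dioxane) gives the methyl ketone F4. Detrifluoroacetylative diazo transfer under kinetic enolisation of the methyl group (LiN(SiMe3)2, CF3CO2CH2CF3, −78 °C; then MsN3, Et3N) gives the diazoketone F5. Insertion of its carbenoid into the O–H bond of 32 (Rh2(OAc)4, CH2Cl2) gives the α-alkoxy ketone F6. Kinetic enolisation toward the OCH2 group and triflation (LiN(SiMe3)2, PhNTf2, −78 °C) gives the enol triflate F7, and KOt-Bu at −78 °C eliminates triflate to give 35.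

3. Step 7. Deprotonation may occur at the more hindered α-carbon and epimerise the future C4′, the aldolate may revert, and the oxocarbenium ion may lose a proton to a dihydrofuran before hydride capture, which would erode the C4′/C5′ relationship. The fallback closes the oxolane by oxa-Michael addition instead of hemiketal reduction, sets out from diketone 13 and aldehyde 14, and comes back at 17. Aldol condensation (LiN(SiMe3)2, then MsCl/Et3N and DBU) gives the 2-arylidene-1,4-diketone F8. Oxazaborolidine-catalysed reduction ((S)-2-methyl-CBS-oxazaborolidine, catecholborane, toluene, −78 °C, conditions that leave the terminal alkyne alone) of the saturated aryl ketone, which should react before the hindered cross-conjugated enone, sets C5′ under catalyst control and gives the hydroxy enone F9. NaOMe in MeOH/THF then closes the ring by reversible 5-exo oxa-Michael addition under thermodynamic control to give 17.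

**Further compounds**

F1 | step 21 | carboxylic acid from 35 (C≡C–SiMe3 end converted into CH2CO2H) | OC(=O)CC[C@H](OCc9ccccc9)[C@@H](c7ccc(OCc9ccccc9)cc7)OC#C[C@H](c7ccc(OCc9ccccc9)cc7)[C@H]4[C@H](C(O[Si](CC)(CC)CC)c8ccc(OCc9ccccc9)cc8OCc9ccccc9)[C@@H](c7ccc(OCc9ccccc9)cc7)O[C@H]4c8ccc(OCc9ccccc9)cc8OCc9ccccc9
F2 | step 21 | pyran-fused 3-alkoxycyclobutenone (C5 carbonyl, C8 bears the arm, C4a sp3) | O=C1C([C@H](c7ccc(OCc9ccccc9)cc7)[C@H]4[C@H](C(O[Si](CC)(CC)CC)c8ccc(OCc9ccccc9)cc8OCc9ccccc9)[C@@H](c7ccc(OCc9ccccc9)cc7)O[C@H]4c8ccc(OCc9ccccc9)cc8OCc9ccccc9)=C2O[C@H](c7ccc(OCc9ccccc9)cc7)[C@@H](OCc9ccccc9)CC12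
F3 | step 21 | C5 phenol: 39 lacking the O5 silyl group | c9ccccc9CO[C@H]1Cc2c(O)c([C@H](c7ccc(OCc9ccccc9)cc7)[C@H]4[C@H](C(O[Si](CC)(CC)CC)c8ccc(OCc9ccccc9)cc8OCc9ccccc9)[C@@H](c7ccc(OCc9ccccc9)cc7)O[C@H]4c8ccc(OCc9ccccc9)cc8OCc9ccccc9)c(O[Si](C(C)C)(C(C)C)C(C)C)c([C@H](c7ccc(OCc9ccccc9)cc7)[C@H]4[C@H](C(O[Si](CC)(CC)CC)c8ccc(OCc9ccccc9)cc8OCc9ccccc9)[C@@H](c7ccc(OCc9ccccc9)cc7)O[C@H]4c8ccc(OCc9ccccc9)cc8OCc9ccccc9)c2O[C@@H]1c7ccc(OCc9ccccc9)cc7
F4 | step 19 | methyl ketone from hydration of 19 | CC(=O)[C@H](c7ccc(OCc9ccccc9)cc7)[C@H]4[C@H](C(O[Si](CC)(CC)CC)c8ccc(OCc9ccccc9)cc8OCc9ccccc9)[C@@H](c7ccc(OCc9ccccc9)cc7)O[C@H]4c8ccc(OCc9ccccc9)cc8OCc9ccccc9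
F5 | step 19 | diazoketone from F4 | [N-]=[N+]=CC(=O)[C@H](c7ccc(OCc9ccccc9)cc7)[C@H]4[C@H](C(O[Si](CC)(CC)CC)c8ccc(OCc9ccccc9)cc8OCc9ccccc9)[C@@H](c7ccc(OCc9ccccc9)cc7)O[C@H]4c8ccc(OCc9ccccc9)cc8OCc9ccccc9
F6 | step 19 | α-alkoxy ketone from F5 and 32 | C[Si](C)(C)C#CC[C@H](OCc9ccccc9)[C@@H](c7ccc(OCc9ccccc9)cc7)OCC(=O)[C@H](c7ccc(OCc9ccccc9)cc7)[C@H]4[C@H](C(O[Si](CC)(CC)CC)c8ccc(OCc9ccccc9)cc8OCc9ccccc9)[C@@H](c7ccc(OCc9ccccc9)cc7)O[C@H]4c8ccc(OCc9ccccc9)cc8OCc9ccccc9
F7 | step 19 | enol triflate of F6 (E/Z mixture) | C[Si](C)(C)C#CC[C@H](OCc9ccccc9)[C@@H](c7ccc(OCc9ccccc9)cc7)OC=C(OS(=O)(=O)C(F)(F)F)[C@H](c7ccc(OCc9ccccc9)cc7)[C@H]4[C@H](C(O[Si](CC)(CC)CC)c8ccc(OCc9ccccc9)cc8OCc9ccccc9)[C@@H](c7ccc(OCc9ccccc9)cc7)O[C@H]4c8ccc(OCc9ccccc9)cc8OCc9ccccc9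
F8 | step 7 | 2-arylidene-1,4-diketone from 13 and 14 | C#C[C@H](c7ccc(OCc9ccccc9)cc7)[C@@H](C(=Cc7ccc(OCc9ccccc9)cc7)C(=O)c8ccc(OCc9ccccc9)cc8OCc9ccccc9)C(=O)c8ccc(OCc9ccccc9)cc8OCc9ccccc9
F9 | step 7 | hydroxy enone from F8 (carbinol configuration as C5′ of 17) | C#C[C@H](c7ccc(OCc9ccccc9)cc7)[C@@H](C(=Cc7ccc(OCc9ccccc9)cc7)C(=O)c8ccc(OCc9ccccc9)cc8OCc9ccccc9)[C@@H](O)c8ccc(OCc9ccccc9)cc8OCc9ccccc9
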